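(The readings stem from a simulated flask from invented constants; noise was put on by code.)

Two questions stand on this flask: how far G has reacted at 15 h, and what share of free Z and X together is free Z.

| flask | G | Z | remark | time |
|---|---|---|---|---|
| gamma | 0.27 M | 1.2 equiv | run made earlier |  |
| zeta | 0.60 M | 1.2 equiv | run made earlier |  |
| delta | 0.40 M | 0.60 equiv | run made earlier |  |
| flask | 0.40 M | 1.20 equiv |  | 15 h |

- gamma (time / h: G / %, J / %): 0.667: 41, 59; 1.33: 37, 60; 2.50: 36, 65; 5.00: 33, 67; 10.0: 31, 68
- zeta (time / h: G / %, J / %): 0.667: 39, 60; 1.33: 38, 65; 2.50: 37, 63; 5.00: 32, 69; 10.0: 31, 70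
- delta (time / h: G / %, J / %): 2.00: 67, 33; 4.00: 63, 36; 5.00: 63, 38; 8.00: 61, 40; 10.0: 61, 37

(standard deviation of a reading: 1.5 percentage points)

- part of the G that has reacted at 15 h
- share of free Z in free Z and X together, at 15 h

- the earlier runs do not show how much of Z is bound; that part of a forecast is a guess

The bench rule says one Z takes one G, so 1.20 equiv of Z should clear G. The gamma run marks where that rule stops: its first reading has 59.0% of G reacted, a ratio of 2.03 Z charged per G reacted, so I take Z as the limiting reagent. Delta, with half the equivalents of Z of gamma, reads 33.0% reacted at its first reading, 2.00 h, so I scale this burst with the equivalents of Z.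

Past the burst G creeps in the earlier runs, so I work in logarithms. In gamma the overshoot beyond the burst is 4 percentage points at 1.33 h and 10 points at 10.0 h. The creep exponent, powers of ten of overshoot gained per power of ten of time, reads 0.454, roughly, given the scatter. Gamma and zeta both read G 31% and 31% at 10.0 h across a factor of 2.22 in concentration, so I read this flask off gamma's curve. For this flask I estimate the overshoot at 15 h as 12 points, which gives 71.0% reacted. For free Z I reckon nothing.

The forecast says 70.5% and 10%, the free share being “a guess, since the runs do not show bound Z”.

The flask gives 71.6% reacted and 0.0717% free, against my 71.0%. At 15 h the flask holds 0.029% of its charged Z free, less than the 28% of its charged G left. The same exponent gives 67.8% at 7.50 h, where the flask stands at 68.3%.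

    G + Z → L + J (k = 0.0240 M⁻¹ s⁻¹)
    Z + L ⇌ X, settled at all times (K = 15000 M⁻¹)
    Z ⇌ E (K = 2.40, k = 0.00900 s⁻¹)

For a neighbour flask with 0.720 equiv of Z I scale the burst to 35.4%. I borrow delta's overshoot, read as 9.5 points at 10.0 h, and the exponent carries it to 15 h, which gives an estimate of 46.8%; the computed result for that neighbour is 47.4%.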